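**Retrosynthetic overview**
1. The target comes from triacetylation of a triol lactone, which comes from a one-pot acidic unmasking and γ-lactonisation of a ten-membered carbocycle closed at C6–C7 by a Nozaki–Hiyama–Kishi reaction.
2. C7–C9 and C17–C19 are built on a C9 aldehyde: Felkin aldol of a glyoxylate dithiane (C9), then chelation-controlled propionate aldol at the C8 ketone (C8, C17).
3. C2–C6 come from MeLi on a ring A carboxylic acid, enolate allylation with a (Z)-iodoallyl bromide, and a 14-OH-directed syn reduction (C2).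
4. Key step: ring A with quaternary C1 and C10 is formed by an Ireland–Claisen ring contraction ([3,3], boat) of a trans-4-silyloxy-6-[(Z)-alkenyl] δ-lactone.
5. The δ-lactone comes from (R)-3-silyloxyglutaric half ester (the only chiral input) and a (Z)-alkenyllithium. Ring order: δ-lactone (sacrificial) → ring A → acetonide (temporary) → ten-membered ring → γ-lactone.

Assumption 1: briarane numbering is used for intermediates (C1 quaternary fusion carbon with Me-15; C2, C9, C14 the oxygenated CH; C5 bears Me-16; C7 lactone O; C8 tertiary OH; C10 fusion CH; C11(Me-20)=C12; C17 bears Me-18; C19 lactone C=O). "As in the target" means the same spatial arrangement as in the given SMILES.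
Assumption 2: compound 9 is the commercial bulk statin side-chain building block.

Step 1
Reactants: 1 but-2-yn-1-ol
Product: 3 (Z)-3-iodobut-2-en-1-ol, via cyclic alkenylalanate 2 (not isolated)
Conditions: NaAlH2(OCH2CH2OMe)2, THF, 0 °C to rt; then I2, THF, −78 °C to 0 °C
Reagents that add atoms: iodine, II
Why: Trans-hydroalumination of the propargylic alcohol places Al on C3 cis to CH2O in a five-membered alanate, and iodinolysis with retention gives the Z iodide.

Step 2
Reactants: 3 (Z)-3-iodobut-2-en-1-ol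
Product: 4 (Z)-tert-butyl[(3-iodobut-2-en-1-yl)oxy]diphenylsilane
Conditions: t-BuPh2SiCl, imidazole, CH2Cl2, 0 °C to rt
Reagents that add atoms: tert-butyl(chloro)diphenylsilane, CC(C)(C)[Si](Cl)(c1ccccc1)c1ccccc1
Why: Standard silylation of a primary alcohol; the robust silyl ether prevents the later (Z)-γ-oxy enone from closing to a furan.

Step 3
Reactants: 5 prop-2-yn-1-ol
Product: 7 (Z)-3-iodo-2-methylprop-2-en-1-ol, via cyclic alkenylmagnesium alkoxide 6 (not isolated)
Conditions: MeMgBr (2.5 equiv), CuI (10 mol %), THF, −10 °C to rt; then I2, 0 °C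
Reagents that add atoms: methylmagnesium bromide, C[Mg]Br; iodine, II
Why: CuI-catalysed anti-carbomagnesiation (Duboudin) puts Me on C2 and Mg on C3 cis to CH2O, and iodinolysis with retention fixes the Z geometry.

Step 4
Reactants: 7 (Z)-3-iodo-2-methylprop-2-en-1-ol
Product: 8 (Z)-3-bromo-1-iodo-2-methylprop-1-ene
Conditions: CBr4, PPh3, CH2Cl2, 0 °C
Reagents that add atoms: tetrabromomethane, BrC(Br)(Br)Br
Why: Appel bromination of the primary allylic alcohol leaves the alkenyl iodide and its geometry untouched.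

Step 5
Reactants: 9 (3R)-3-[(tert-butyldimethylsilyl)oxy]pentanedioic acid 1-methyl ester
Product: 10 (3S)-3-[(tert-butyldimethylsilyl)oxy]-5-[methoxy(methyl)amino]-5-oxopentanoic acid
Conditions: MeNH(OMe)·HCl, i-PrMgCl (5 equiv), THF, −20 °C to 0 °C; aq. citric acid
Reagents that add atoms: N,O-dimethylhydroxylamine hydrochloride, CNOC.Cl
Why: Weinreb amidation of the methyl ester by the chloromagnesium amide while the acid is shielded as its carboxylate; the stereocentre (later C14) is untouched.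

Step 6
Reactants: 10 (3S)-3-[(tert-butyldimethylsilyl)oxy]-5-[methoxy(methyl)amino]-5-oxopentanoic acid
Product: 11 (3S)-3-hydroxy-5-[methoxy(methyl)amino]-5-oxopentanoic acid
Conditions: aq. HF (48 %), MeCN, 0 °C to rt
Reagents that add atoms: none
Why: Fluoride-assisted desilylation frees the hydroxyl needed to direct the next reduction, and is done before the sensitive (Z)-enone exists.

Step 7
Reactants: 11 (3S)-3-hydroxy-5-[methoxy(methyl)amino]-5-oxopentanoic acid; 4 (Z)-tert-butyl[(3-iodobut-2-en-1-yl)oxy]diphenylsilane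
Product: 13 (3S,6Z)-8-[(tert-butyldiphenylsilyl)oxy]-3-hydroxy-6-methyl-5-oxooct-6-enoic acid, via alkenyllithium 12 (not isolated)
Conditions: 4, t-BuLi (2 equiv), Et2O, −78 °C; added to 11 pre-treated with i-PrMgCl (2 equiv), THF, −78 °C to −20 °C; aq. NaH2PO4
Reagents that add atoms: none
Why: Iodine–lithium exchange with retention, then Weinreb ketone synthesis through a stable chelated tetrahedral adduct, gives the (Z)-enone without over-addition.

Step 8
Reactants: 13 (3S,6Z)-8-[(tert-butyldiphenylsilyl)oxy]-3-hydroxy-6-methyl-5-oxooct-6-enoic acid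
Product: 15 (4S,6R)-6-[(Z)-4-(tert-butyldiphenylsilyloxy)but-2-en-2-yl]-4-hydroxytetrahydro-2H-pyran-2-one, via dihydroxy acid 14 (not isolated)
Conditions: Et2BOMe, NaBH4, THF/MeOH (4:1), −78 °C; AcOH, MeOH co-evaporation; then PPTS (cat.), toluene, 40 °C
Reagents that add atoms: none
Why: Narasaka–Prasad reduction (external axial hydride on the boron chelate) gives the 1,3-syn diol, and δ-lactonisation then places the 4-oxygen and the 6-alkenyl group trans.

Step 9
Reactants: 15 (4S,6R)-6-[(Z)-4-(tert-butyldiphenylsilyloxy)but-2-en-2-yl]-4-hydroxytetrahydro-2H-pyran-2-one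
Product: 18 (3R,4S,6R)-6-[(Z)-4-(tert-butyldiphenylsilyloxy)but-2-en-2-yl]-3-methyl-4-(triethylsilyloxy)tetrahydro-2H-pyran-2-one, via dilithium alkoxide-enolate 16 (not isolated), via lithium alkoxide of the methylated lactone 17 (not isolated)
Conditions: LiN(i-Pr)2 (2.2 equiv), THF, −78 °C to −40 °C; MeI, DMPU, −78 °C; then Et3SiCl, DMAP (cat.), −78 °C to 0 °C
Reagents that add atoms: iodomethane, CI; chlorotriethylsilane, CC[Si](Cl)(CC)CC
Why: Fráter–Seebach-type alkylation of the alkoxide–enolate dianion (no β-elimination, Me anti to O) and in-pot silylation; the C3 configuration is irrelevant because it is planarised in the next step.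

Step 10
Reactants: 18 (3R,4S,6R)-6-[(Z)-4-(tert-butyldiphenylsilyloxy)but-2-en-2-yl]-3-methyl-4-(triethylsilyloxy)tetrahydro-2H-pyran-2-one
Product: 21 (1R,2S,6S)-2-{[(tert-butyldiphenylsilyl)oxy]methyl}-1,3-dimethyl-6-[(triethylsilyl)oxy]cyclohex-3-ene-1-carboxylic acid, via trimethylsilyl ketene acetal 19 (not isolated), via trimethylsilyl ester 20 (not isolated)
Conditions: Me3SiCl/Et3N, THF, −78 °C, then LiN(i-Pr)2 (1.3 equiv); −78 °C to rt, then toluene, 90 °C; K2CO3, MeOH/H2O; NaH2PO4 to pH 5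
Reagents that add atoms: none
Why: Ireland–Claisen ring contraction: the [3,3] shift runs through the boat array enforced by the lactone, so C1–C10 forms on the face carrying the alkenyl group (anti to OSiEt3, hence 14-O cis to CO2H), and the Z alkene places CH2OSi trans to CO2H, which sets C1 and C10 as in the target and creates ring A with the C11=C12 double bond.

Step 11
Reactants: 21 (1R,2S,6S)-2-{[(tert-butyldiphenylsilyl)oxy]methyl}-1,3-dimethyl-6-[(triethylsilyl)oxy]cyclohex-3-ene-1-carboxylic acid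
Product: 22 1-[(1R,2S,6S)-2-{[(tert-butyldiphenylsilyl)oxy]methyl}-1,3-dimethyl-6-[(triethylsilyl)oxy]cyclohex-3-en-1-yl]ethan-1-one
Conditions: MeLi (3.5 equiv), Et2O, 0 °C to rt; inverse quench into cold aq. NaH2PO4
Reagents that add atoms: methyllithium, [Li]C
Why: Addition of MeLi to the lithium carboxylate gives a stable dilithio gem-diolate that collapses to the methyl ketone only on hydrolysis.

Step 12
Reactants: 22 1-[(1R,2S,6S)-2-{[(tert-butyldiphenylsilyl)oxy]methyl}-1,3-dimethyl-6-[(triethylsilyl)oxy]cyclohex-3-en-1-yl]ethan-1-one; 8 (Z)-3-bromo-1-iodo-2-methylprop-1-ene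
Product: 24 (4Z)-1-[(1R,2S,6S)-2-{[(tert-butyldiphenylsilyl)oxy]methyl}-1,3-dimethyl-6-[(triethylsilyl)oxy]cyclohex-3-en-1-yl]-5-iodo-4-methylpent-4-en-1-one, via lithium enolate 23 (not isolated)
Conditions: LiN(i-Pr)2, THF, −78 °C; 8, DMPU, −78 °C to −30 °C
Reagents that add atoms: none
Why: Enolate alkylation (SN2 at the allylic bromide); only the methyl side can enolise because C1 is quaternary, and the silyl ether at C14 blocks retro-aldol.

Step 13
Reactants: 24 (4Z)-1-[(1R,2S,6S)-2-{[(tert-butyldiphenylsilyl)oxy]methyl}-1,3-dimethyl-6-[(triethylsilyl)oxy]cyclohex-3-en-1-yl]-5-iodo-4-methylpent-4-en-1-one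
Product: 25 (4Z)-1-[(1R,2S,6S)-6-hydroxy-2-(hydroxymethyl)-1,3-dimethylcyclohex-3-en-1-yl]-5-iodo-4-methylpent-4-en-1-one
Conditions: HF·pyridine, THF/pyridine, 0 °C to rt
Reagents that add atoms: none
Why: Buffered fluoride desilylation removes both silyl ethers without retro-aldol of the β-hydroxy ketone.

Step 14
Reactants: 25 (4Z)-1-[(1R,2S,6S)-6-hydroxy-2-(hydroxymethyl)-1,3-dimethylcyclohex-3-en-1-yl]-5-iodo-4-methylpent-4-en-1-one
Product: 26 2,14-syn triol: ring A of 25 carrying at C1 the (Z)-1-hydroxy-5-iodo-4-methylpent-4-enyl chain with C2 as in the target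
Conditions: Et2BOMe, NaBH4, THF/MeOH (4:1), −78 °C; AcOH, MeOH co-evaporation
Reagents that add atoms: none
Why: Narasaka–Prasad reduction: in the boron chelate between 14-OH and the C2 ketone (C13 equatorial) the external hydride attacks axially, giving the 2,14-syn diol and so C2 as in the target.

Step 15
Reactants: 26 2,14-syn triol
Product: 27 2,14-O-isopropylidene acetal of 26 (cis-fused 1,3-dioxane; CH2OH at C10 free)
Conditions: Me2C(OMe)2, PPTS (cat.), acetone, 0 °C to rt
Reagents that add atoms: 2,2-dimethoxypropane, COC(C)(C)OC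
Why: Only the syn-1,3-diol can form a six-membered isopropylidene acetal, so the primary C9 hydroxyl stays free.

Step 16
Reactants: 27 2,14-O-isopropylidene acetal with free C9 hydroxyl
Product: 28 C9 aldehyde (acetonide of ring A; C10 as in the target)
Conditions: Dess–Martin periodinane, NaHCO3, CH2Cl2, 0 °C to rt; used crude
Reagents that add atoms: none
Why: Buffered Dess–Martin oxidation gives the β,γ-unsaturated aldehyde without epimerisation at C10 or migration of the double bond.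

Step 17
Reactants: 28 C9 aldehyde
Product: 30 ethyl 2-[(methoxymethoxy)(ring A acetonide)methyl]-1,3-dithiane-2-carboxylate with C9 as in the target, via lithium aldolate 29 (not isolated)
Conditions: ethyl 1,3-dithiane-2-carboxylate, LiN(i-Pr)2, THF, −78 °C; 28, −78 °C; then MeOCH2Cl, DMPU, −78 °C to 0 °C
Reagents that add atoms: ethyl 1,3-dithiane-2-carboxylate, CCOC(=O)C1SCCCS1; chloromethyl methyl ether, COCCl
Why: Aldol addition of the glyoxylate acyl-anion equivalent under Felkin–Anh control (attack anti to the quaternary C1 branch, past H-10) sets C9, and the aldolate is capped as its MOM ether before retro-aldol can occur.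

Step 18
Reactants: 30 MOM-protected dithiane ester
Product: 31 ethyl 3-(methoxymethoxy)-2-oxo-3-(ring A acetonide)propanoate (α-keto ester; C8 ketone)
Conditions: N-chlorosuccinimide, AgNO3, 2,6-lutidine, MeCN/H2O (4:1), 0 °C, 10 min
Reagents that add atoms: water, O
Why: Corey–Erickson oxidative hydrolysis of the dithiane unmasks the C8 ketone under buffered conditions that spare the trisubstituted alkenes, the alkenyl iodide and the acetals.

Step 19
Reactants: 31 α-keto ester
Product: 33 1-ethyl 4-tert-butyl 2-[(methoxymethoxy)(ring A acetonide)methyl]-3-methyl-2-(triethylsilyloxy)butanedioate with C8, C9 and C17 as in the target, via bromomagnesium aldolate 32 (not isolated)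
Conditions: tert-butyl propanoate, LiN(i-Pr)2, THF, −78 °C; MgBr2·OEt2; 31, −78 °C; then Et3SiOTf, 2,6-lutidine, −78 °C to 0 °C
Reagents that add atoms: tert-butyl propanoate, CCC(=O)OC(C)(C)C; triethylsilyl trifluoromethanesulfonate, CC[Si](CC)(CC)OS(=O)(=O)C(F)(F)F
Why: Chelation-controlled aldol addition: Mg bridges the C8 carbonyl and the 9-OMOM oxygen (Cram chelate, attack anti to C10) and the E enolate reacts through a Zimmerman–Traxler chair with the ester group equatorial, which sets C8 and C17; silylation of the tertiary alkoxide blocks retro-aldol.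

Step 20
Reactants: 33 silylated diester
Product: 34 tert-butyl 3-formyl-4-(methoxymethoxy)-2-methyl-3-(triethylsilyloxy)-4-(ring A acetonide)butanoate (C7 aldehyde)
Conditions: i-Bu2AlH (1.5 equiv), CH2Cl2, −78 °C; aq. KNaC4H4O6
Reagents that add atoms: none
Why: Partial reduction of the α-silyloxy ethyl ester through a stable tetrahedral aluminate, while the tert-butyl ester is inert at −78 °C.

Step 21
Reactants: 34 C7 aldehyde bearing the (Z)-alkenyl iodide
Product: 35 ten-membered carbocycle: (5Z)-ene, 7-hydroxy, 8-OSiEt3 with the CH(CH3)CO2t-Bu arm on C8, 9-OMOM, 2,14-acetonide; all stereocentres as in the target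
Conditions: CrCl2 (15 equiv), NiCl2 (1 mol % of CrCl2), DMSO/THF, rt, 0.002 M, slow addition
Reagents that add atoms: none
Why: Nozaki–Hiyama–Kishi macrocyclisation (zerovalent nickel inserts into C–I, transmetalation gives the alkenyl species of trivalent chromium with retention of the Z geometry); polar Felkin–Anh addition anti to the non-chelating 8-OSiEt3 and past the smaller C17 branch sets C7.

Step 22
Reactants: 35 protected ten-membered carbocycle
Product: 36 triol γ-lactone
Conditions: CF3CO2H/CH2Cl2/H2O (9:9:1), 0 °C to rt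
Reagents that add atoms: none
Why: Acidolysis cleaves the tert-butyl ester, silyl ether, acetonide and MOM ether, and the liberated acid lactonises onto the already free 7-OH (the 9-oxygen is unmasked last), closing the γ-lactone.

Step 23
Reactants: 36 triol γ-lactone
Product: 37 target
Conditions: Ac2O, pyridine, DMAP (cat.), CH2Cl2, rt
Reagents that add atoms: acetic anhydride, CC(=O)OC(C)=O
Why: Acetylation of the three secondary hydroxyls (C2, C9, C14); the hindered tertiary 8-OH does not react.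

**Compound list**
1 | but-2-yn-1-ol | CC#CCO | starting material
2 | cyclic alkenylalanate (sodium salt) | CC1=CCO[Al-]1(OCCOC)OCCOC.[Na+] | intermediate (not isolated)
3 | (Z)-3-iodobut-2-en-1-ol | I/C(C)=C\CO | intermediate
4 | (Z)-tert-butyl[(3-iodobut-2-en-1-yl)oxy]diphenylsilane | I/C(C)=C\CO[Si](c1ccccc1)(c1ccccc1)C(C)(C)C | intermediate
5 | prop-2-yn-1-ol | C#CCO | starting material
6 | cyclic alkenylmagnesium alkoxide | CC1=C[Mg]OC1 | intermediate (not isolated)
7 | (Z)-3-iodo-2-methylprop-2-en-1-ol | I/C=C(/C)CO | intermediate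
8 | (Z)-3-bromo-1-iodo-2-methylprop-1-ene | I/C=C(/C)CBr | intermediate
9 | (3R)-3-[(tert-butyldimethylsilyl)oxy]pentanedioic acid 1-methyl ester | COC(=O)C[C@H](O[Si](C)(C)C(C)(C)C)CC(=O)O | starting material
10 | (3S)-3-[(tert-butyldimethylsilyl)oxy]-5-[methoxy(methyl)amino]-5-oxopentanoic acid | CON(C)C(=O)C[C@H](O[Si](C)(C)C(C)(C)C)CC(=O)O | intermediate
11 | (3S)-3-hydroxy-5-[methoxy(methyl)amino]-5-oxopentanoic acid | CON(C)C(=O)C[C@H](O)CC(=O)O | intermediate
12 | (E)-[4-(tert-butyldiphenylsilyloxy)but-2-en-2-yl]lithium | [Li]/C(C)=C\CO[Si](c1ccccc1)(c1ccccc1)C(C)(C)C | intermediate (not isolated)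
13 | (3S,6Z)-8-[(tert-butyldiphenylsilyl)oxy]-3-hydroxy-6-methyl-5-oxooct-6-enoic acid | OC(=O)C[C@@H](O)CC(=O)/C(C)=C\CO[Si](c1ccccc1)(c1ccccc1)C(C)(C)C | intermediate
14 | (3S,5R,6Z)-8-[(tert-butyldiphenylsilyl)oxy]-3,5-dihydroxy-6-methyloct-6-enoic acid | OC(=O)C[C@@H](O)C[C@@H](O)/C(C)=C\CO[Si](c1ccccc1)(c1ccccc1)C(C)(C)C | intermediate (not isolated)
15 | (4S,6R)-6-[(Z)-4-(tert-butyldiphenylsilyloxy)but-2-en-2-yl]-4-hydroxytetrahydro-2H-pyran-2-one | O=C1O[C@@H](/C(C)=C\CO[Si](c2ccccc2)(c2ccccc2)C(C)(C)C)C[C@H](O)C1 | intermediate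
16 | dilithium alkoxide-enolate of 15 | [Li]OC1=C[C@@H](O[Li])C[C@H](/C(C)=C\CO[Si](c2ccccc2)(c2ccccc2)C(C)(C)C)O1 | intermediate (not isolated)
17 | lithium alkoxide of the trans-3-methyl lactone | O=C1O[C@@H](/C(C)=C\CO[Si](c2ccccc2)(c2ccccc2)C(C)(C)C)C[C@H](O[Li])[C@H]1C | intermediate (not isolated)
18 | (3R,4S,6R)-6-[(Z)-4-(tert-butyldiphenylsilyloxy)but-2-en-2-yl]-3-methyl-4-(triethylsilyloxy)tetrahydro-2H-pyran-2-one | O=C1O[C@@H](/C(C)=C\CO[Si](c2ccccc2)(c2ccccc2)C(C)(C)C)C[C@H](O[Si](CC)(CC)CC)[C@H]1C | intermediate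
19 | trimethylsilyl ketene acetal of 18 (2-alkenyl-5-methyl-4-triethylsilyloxy-6-trimethylsilyloxy-3,4-dihydro-2H-pyran) | C[Si](C)(C)OC1=C(C)[C@@H](O[Si](CC)(CC)CC)C[C@H](/C(C)=C\CO[Si](c2ccccc2)(c2ccccc2)C(C)(C)C)O1 | intermediate (not isolated)
20 | trimethylsilyl ester of 21 | CC[Si](CC)(CC)O[C@H]1CC=C(C)[C@H](CO[Si](c2ccccc2)(c2ccccc2)C(C)(C)C)[C@@]1(C)C(=O)O[Si](C)(C)C | intermediate (not isolated)
21 | (1R,2S,6S)-2-{[(tert-butyldiphenylsilyl)oxy]methyl}-1,3-dimethyl-6-[(triethylsilyl)oxy]cyclohex-3-ene-1-carboxylic acid (briarane C1, C10, C14 as in the target) | CC[Si](CC)(CC)O[C@H]1CC=C(C)[C@H](CO[Si](c2ccccc2)(c2ccccc2)C(C)(C)C)[C@@]1(C)C(=O)O | intermediate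
22 | 1-[(1R,2S,6S)-2-{[(tert-butyldiphenylsilyl)oxy]methyl}-1,3-dimethyl-6-[(triethylsilyl)oxy]cyclohex-3-en-1-yl]ethan-1-one | CC[Si](CC)(CC)O[C@H]1CC=C(C)[C@H](CO[Si](c2ccccc2)(c2ccccc2)C(C)(C)C)[C@@]1(C)C(C)=O | intermediate
23 | lithium enolate of 22 | CC[Si](CC)(CC)O[C@H]1CC=C(C)[C@H](CO[Si](c2ccccc2)(c2ccccc2)C(C)(C)C)[C@@]1(C)C(=C)O[Li] | intermediate (not isolated)
24 | (4Z)-1-[(1R,2S,6S)-2-{[(tert-butyldiphenylsilyl)oxy]methyl}-1,3-dimethyl-6-[(triethylsilyl)oxy]cyclohex-3-en-1-yl]-5-iodo-4-methylpent-4-en-1-one | CC[Si](CC)(CC)O[C@H]1CC=C(C)[C@H](CO[Si](c2ccccc2)(c2ccccc2)C(C)(C)C)[C@@]1(C)C(=O)CC/C(C)=C\I | intermediate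
25 | (4Z)-1-[(1R,2S,6S)-6-hydroxy-2-(hydroxymethyl)-1,3-dimethylcyclohex-3-en-1-yl]-5-iodo-4-methylpent-4-en-1-one | O[C@H]1CC=C(C)[C@H](CO)[C@@]1(C)C(=O)CC/C(C)=C\I | intermediate
26 | 2,14-syn triol (C2 as in the target) | O[C@H]1CC=C(C)[C@H](CO)[C@@]1(C)[C@H](O)CC/C(C)=C\I | intermediate
27 | 2,14-O-isopropylidene acetal with free C9 hydroxyl | CC2(C)O[C@H]1CC=C(C)[C@H](CO)[C@@]1(C)[C@@H](CC/C(C)=C\I)O2 | intermediate
28 | C9 aldehyde | CC2(C)O[C@H]1CC=C(C)[C@H](C=O)[C@@]1(C)[C@@H](CC/C(C)=C\I)O2 | intermediate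
29 | lithium aldolate (C9–OLi, dithiane ester) | CC2(C)O[C@H]1CC=C(C)[C@H]([C@@H](O[Li])C3(SCCCS3)C(=O)OCC)[C@@]1(C)[C@@H](CC/C(C)=C\I)O2 | intermediate (not isolated)
30 | 9-O-methoxymethyl dithiane ethyl ester (C9 as in the target) | CC2(C)O[C@H]1CC=C(C)[C@H]([C@@H](OCOC)C3(SCCCS3)C(=O)OCC)[C@@]1(C)[C@@H](CC/C(C)=C\I)O2 | intermediate
31 | α-keto ester (C8 ketone, C7 ethyl ester) | CC2(C)O[C@H]1CC=C(C)[C@H]([C@@H](OCOC)C(=O)C(=O)OCC)[C@@]1(C)[C@@H](CC/C(C)=C\I)O2 | intermediate
32 | bromomagnesium aldolate | CC2(C)O[C@H]1CC=C(C)[C@H]([C@@H](OCOC)[C@@](O[Mg]Br)(C(=O)OCC)[C@@H](C)C(=O)OC(C)(C)C)[C@@]1(C)[C@@H](CC/C(C)=C\I)O2 | intermediate (not isolated)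
33 | 8-O-triethylsilyl diester (C7 ethyl ester, C19 tert-butyl ester; C8, C9, C17 as in the target) | CC2(C)O[C@H]1CC=C(C)[C@H]([C@@H](OCOC)[C@@](O[Si](CC)(CC)CC)(C(=O)OCC)[C@@H](C)C(=O)OC(C)(C)C)[C@@]1(C)[C@@H](CC/C(C)=C\I)O2 | intermediate
34 | C7 aldehyde | CC2(C)O[C@H]1CC=C(C)[C@H]([C@@H](OCOC)[C@@](O[Si](CC)(CC)CC)(C=O)[C@@H](C)C(=O)OC(C)(C)C)[C@@]1(C)[C@@H](CC/C(C)=C\I)O2 | intermediate
35 | protected ten-membered carbocycle (7-OH, 8-OSiEt3, 9-OMOM, 2,14-acetonide, tert-butyl ester) | CC4(C)O[C@H]1CC=C(C)[C@@H]2[C@@H](OCOC)[C@](O[Si](CC)(CC)CC)([C@@H](C)C(=O)OC(C)(C)C)[C@@H](O)/C=C(/C)CC[C@@H](O4)[C@@]12C | intermediate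
36 | 2,9,14-tri-O-deacetyl derivative of the target | O[C@H]1CC=C(C)[C@@H]2[C@@H](O)[C@@]3(O)[C@H](/C=C(/C)CC[C@@H](O)[C@@]12C)OC(=O)[C@@H]3C | intermediate
37 | target | CC(=O)O[C@H]1CC=C(C)[C@@H]2[C@@H](OC(C)=O)[C@@]3(O)[C@H](/C=C(/C)CC[C@@H](OC(C)=O)[C@@]12C)OC(=O)[C@@H]3C | target

**Step count and risks**
Total: 23 steps (19 in the main line from 9, plus 2 each for reagents 4 and 8). Longest linear sequence: 19 steps (9 → 37, steps 5–23; the branch from 1 through 4 is equally long).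

Stereocentre origin: C14 is bought in 9. C1 and C10 come from step 10, C2 from step 14, C9 from step 17, C8 and C17 from step 19, and C7 from step 21, all by substrate control.

The three steps most likely to fail:

Step 10 (Ireland–Claisen ring contraction). The β-silyloxy lactone enolate can eliminate, and the boat array has to build a quaternary centre. Fallback: from 18, MeLi (1 equiv, THF, −78 °C) gives the methyl lactol (2-hydroxy-2,3-dimethyl tetrahydropyran) F1. MsCl/Et3N dehydrates it to the cyclic enol ether (2-alkenyl-5,6-dimethyl-4-triethylsilyloxy-3,4-dihydro-2H-pyran) F2. Heating F2 (xylene, 140 °C, trace Et3N) brings about the neutral thermal Claisen rearrangement of an alkenyl dihydropyran through the same boat array and gives methyl ketone 22 directly, so no ester enolate is needed and step 11 is bypassed.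

Step 19 (aldol at the C8 ketone). Facial control at C8 rests on chelation; the C17 methyl configuration is the less secure element. Fallback, with C17 set by thermodynamic instead of kinetic control: the C17 epimer of the aldol product, 17-epi-33 F3, obtained from 31, is carried through steps 20–23 as 17-epi-34 F4, 17-epi-35 F5, 17-epi-36 F6 and 17-epi-37 F7. F7 is then equilibrated with DBU in toluene at the enolisable lactone α-carbon, where the methyl group should prefer to sit trans to the bulky C9 branch on C8 (cis to 8-OH), which gives 37.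

Step 21 (Nozaki–Hiyama–Kishi macrocyclisation). The ring is ten-membered, the aldehyde is neopentyl, and the C7 configuration is set in the ring closure. Fallback: if closure of 34 gives the C7 epimer 7-epi-35 F8 (or a mixture), Dess–Martin oxidation gives the macrocyclic (Z)-enone F9. Zn(BH4)2 (Et2O, −30 °C) then reduces F9 under chelation between the C7 carbonyl and the 9-OMOM oxygen (β-alkoxy ketone, 1,3-syn selective), so that C7 is set by hydride delivery and the route is rejoined at 35.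

**Further compounds**
F1 | step 10 | methyl lactol from 18 (2-hydroxy-2,3-dimethyl tetrahydropyran, anomers) | CC1(O)O[C@@H](/C(C)=C\CO[Si](c2ccccc2)(c2ccccc2)C(C)(C)C)C[C@H](O[Si](CC)(CC)CC)[C@H]1C
F2 | step 10 | 2-alkenyl-5,6-dimethyl-4-(triethylsilyloxy)-3,4-dihydro-2H-pyran | CC1=C(C)[C@@H](O[Si](CC)(CC)CC)C[C@H](/C(C)=C\CO[Si](c2ccccc2)(c2ccccc2)C(C)(C)C)O1
F3 | step 19 | 17-epi-33 | CC2(C)O[C@H]1CC=C(C)[C@H]([C@@H](OCOC)[C@@](O[Si](CC)(CC)CC)(C(=O)OCC)[C@H](C)C(=O)OC(C)(C)C)[C@@]1(C)[C@@H](CC/C(C)=C\I)O2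
F4 | step 19 | 17-epi-34 | CC2(C)O[C@H]1CC=C(C)[C@H]([C@@H](OCOC)[C@@](O[Si](CC)(CC)CC)(C=O)[C@H](C)C(=O)OC(C)(C)C)[C@@]1(C)[C@@H](CC/C(C)=C\I)O2
F5 | step 19 | 17-epi-35 | CC4(C)O[C@H]1CC=C(C)[C@@H]2[C@@H](OCOC)[C@](O[Si](CC)(CC)CC)([C@H](C)C(=O)OC(C)(C)C)[C@@H](O)/C=C(/C)CC[C@@H](O4)[C@@]12C
F6 | step 19 | 17-epi-36 | O[C@H]1CC=C(C)[C@@H]2[C@@H](O)[C@@]3(O)[C@H](/C=C(/C)CC[C@@H](O)[C@@]12C)OC(=O)[C@H]3C
F7 | step 19 | 17-epi-37 | CC(=O)O[C@H]1CC=C(C)[C@@H]2[C@@H](OC(C)=O)[C@@]3(O)[C@H](/C=C(/C)CC[C@@H](OC(C)=O)[C@@]12C)OC(=O)[C@H]3C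
F8 | step 21 | 7-epi-35 | CC4(C)O[C@H]1CC=C(C)[C@@H]2[C@@H](OCOC)[C@](O[Si](CC)(CC)CC)([C@@H](C)C(=O)OC(C)(C)C)[C@H](O)/C=C(/C)CC[C@@H](O4)[C@@]12C
F9 | step 21 | macrocyclic (5Z)-en-7-one | CC4(C)O[C@H]1CC=C(C)[C@@H]2[C@@H](OCOC)[C@](O[Si](CC)(CC)CC)([C@@H](C)C(=O)OC(C)(C)C)C(=O)/C=C(/C)CC[C@@H](O4)[C@@]12C
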